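**Plan**

- Ring locants: C1 = C(CH3)OH, C2 = CH(side chain), C3 = C(CH3)(homoprenyl), C4 = CHBr, then C5 and C6. Retrosynthetic cuts, in order: the two silyl ethers; C4–Br (back to an axial C4–OH, inversion); the C=C and the adjoining C–C bond of the homoprenyl terminus (back to a γ-lactone C3–CH2–C(=O)–O–C4); C1–CH3; the C2–CH2 bond to the side chain; finally the lactone C4–O bond together with a temporary C5–Br bond.
- Enabling feature: C3, with CH3 and a CH2CO2H arm, is the sp3 carbon of a mirror-symmetric cyclohexa-2,5-diene whose alkenes C4=C5 and C2=C1 are enantiotopic, and C4 needs a heteroatom cis to that arm.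
- Forward: the carbocycle is the ring of benzoic acid (Birch methylation, Arndt–Eistert homologation). Bromolactonisation closes the only new ring, a temporary γ-lactone. C1=C2 becomes the C1 ketone and loss of HBr gives an enone that blocks C6. The side chain, made from (S)-citramalic acid, is joined at C2. Then follow enone reduction, CH3 addition at C1, lactone-to-homoprenyl conversion by two Wittig reactions, OH-to-Br exchange at C4 and desilylation.
- Stereochemistry: C3 from the catalyst; C4–O from the tether, then inverted; C2 by alkylation on the convex face of the bicycle; C1 by methyl addition anti to the C3 methyl; the side-chain carbinol from (S)-citramalic acid.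

Key step: step 4

Assumption: (DHQD)2PHAL is taken to give the (3aS,7S,7aS) lactone 10; if the sense of induction is the opposite, the pseudoenantiomeric (DHQ)2PHAL is used under the same conditions.
The target ring locants C1–C6 are used for all ring intermediates.

**Route**

Step 1
Reactants: 1 benzoic acid; 2 iodomethane
Product: 4 1-methylcyclohexa-2,5-diene-1-carboxylic acid, via dilithium dienediolate 3 (not isolated)
Conditions: Li, NH3(l), THF, −78 °C; then MeI, −78 °C → rt; aq. HCl
Reagents that add atoms: iodomethane (2), CI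
Why: Birch reduction of the benzoate stops at the cross-conjugated dienediolate, which is C-methylated at the ipso carbon (Birch reductive alkylation), giving the quaternary carbon flanked by two equivalent alkenes.

Step 2
Reactants: 4 1-methylcyclohexa-2,5-diene-1-carboxylic acid
Product: 6 2-diazo-1-(1-methylcyclohexa-2,5-dien-1-yl)ethan-1-one, via acid chloride 5 (not isolated)
Conditions: (COCl)2, DMF (cat.), CH2Cl2, 0 °C → rt; evaporate; TMSCHN2 (2 equiv), THF–MeCN, 0 °C → rt
Reagents that add atoms: trimethylsilyldiazomethane, C[Si](C)(C)C=[N+]=[N-]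
Why: The acid chloride acylates the diazoalkane and the silyl group is lost, giving the α-diazo ketone (first half of the Arndt–Eistert homologation) under conditions cold and neutral enough to spare the skipped diene.

Step 3
Reactants: 6 2-diazo-1-(1-methylcyclohexa-2,5-dien-1-yl)ethan-1-one
Product: 8 2-(1-methylcyclohexa-2,5-dien-1-yl)acetic acid, via ketene 7 (not isolated)
Conditions: PhCO2Ag (10 mol %), Et3N, THF–H2O, rt, dark
Reagents that add atoms: water, O
Why: Silver-catalysed Wolff rearrangement moves the tertiary dienyl carbon to the carbene carbon and water adds to the ketene, completing the Arndt–Eistert homologation at a neopentyl position where displacement chemistry would fail.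

Step 4
Reactants: 8 2-(1-methylcyclohexa-2,5-dien-1-yl)acetic acid; 9 N-bromosuccinimide
Product: 10 (3aS,7S,7aS)-7-bromo-3a-methyl-3a,6,7,7a-tetrahydro-1-benzofuran-2(3H)-one
Conditions: (DHQD)2PHAL (hydroquinidine 1,4-phthalazinediyl diether, 10 mol %), NBS (1.1 equiv), CHCl3–hexane, −40 °C
Reagents that add atoms: N-bromosuccinimide (9), O=C1CCC(=O)N1Br
Why: The catalyst's quinuclidine nitrogen pairs with the carboxylic acid and its chiral pocket guides the electrophilic bromine of N-bromosuccinimide onto one of the two enantiotopic ring alkenes; the closest known reaction type is the cinchona-alkaloid-catalysed desymmetrising bromolactonisation of cyclohexa-2,5-dienylacetic acids. The carboxylate opens the bromonium ion anti at the nearer carbon (C4) in a 5-exo-trig closure that forms the γ-lactone. C3 becomes stereogenic only through the catalyst's choice of alkene. The C4–O centre is fixed by the two-atom tether, which reaches only its own face (cis fusion, oxygen cis to the arm), and the C5–Br centre follows from anti addition. The step needs enantiotopic-group selectivity, supplied by the catalyst, and 5-exo over 6-endo closure, supplied by the short tether; the second alkene survives because only one equivalent of the bromine source is used.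

Step 5
Reactants: 10 (3aS,7S,7aS)-7-bromo-3a-methyl-3a,6,7,7a-tetrahydro-1-benzofuran-2(3H)-one
Product: 12 (3aR,7S,7aS)-7-bromo-5-hydroxy-3a-methylhexahydro-1-benzofuran-2(3H)-one, via B-alkyl-9-borabicyclononane 11 (not isolated)
Conditions: 9-BBN, THF, 60 °C; then NaBO3·4H2O, THF–H2O, rt
Reagents that add atoms: sodium perborate (used as the tetrahydrate), [Na+].[O-]OB=O
Why: Hydroboration–oxidation with the bulky dialkylborane places boron on C1, the alkene carbon remote from quaternary C3, and the mild perborate oxidation leaves the lactone closed, so no C4 alkoxide can displace the neighbouring bromide; the C1 carbinol configuration is immaterial because it is oxidised next.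

Step 6
Reactants: 12 (3aR,7S,7aS)-7-bromo-5-hydroxy-3a-methylhexahydro-1-benzofuran-2(3H)-one
Product: 14 (3aR,7aR)-3a-methyl-3a,4-dihydro-1-benzofuran-2,5(3H,7aH)-dione, via β-bromo ketone 13 (not isolated)
Conditions: (COCl)2, DMSO, CH2Cl2, −78 °C; Et3N, −78 °C → rt
Reagents that add atoms: none
Why: Swern oxidation gives the C1 ketone, whose C5 bromide is then β and is lost by E1cB elimination under the triethylamine already present, so the temporary bromide is converted into a C5=C6 enone that leaves C2 as the only enolisable CH2.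

Step 7
Reactants: 15 (S)-citramalic acid
Product: 16 2-[(4S)-2,2,4-trimethyl-5-oxo-1,3-dioxolan-4-yl]acetic acid
Conditions: 2,2-dimethoxypropane, TsOH·H2O (cat.), rt
Reagents that add atoms: 2,2-dimethoxypropane, COC(C)(C)OC
Why: Acid-catalysed acetalisation ties the tertiary hydroxyl and the adjacent carboxyl into a dioxolanone, which differentiates the two carboxyl groups without touching the stereocentre.

Step 8
Reactants: 16 2-[(4S)-2,2,4-trimethyl-5-oxo-1,3-dioxolan-4-yl]acetic acid
Product: 18 (3S)-3-hydroxy-3-methyloxolan-2-one, via hydroxyethyl dioxolanone 17 (not isolated)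
Conditions: BH3·THF, THF, 0 °C → rt; MeOH quench; then TsOH·H2O (cat.), CH2Cl2, rt
Reagents that add atoms: none
Why: Borane reduces the free carboxylic acid much faster than the dioxolanone ester, and acid-catalysed transesterification of the resulting primary alcohol onto the dioxolanone carbonyl closes the γ-lactone with loss of acetone.

Step 9
Reactants: 18 (3S)-3-hydroxy-3-methyloxolan-2-one
Product: 19 (3S)-3-methyloxolane-2,3-diol
Conditions: i-Bu2AlH (2.2 equiv), CH2Cl2, −78 °C; aq. potassium sodium tartrate
Reagents that add atoms: none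
Why: Partial reduction of a lactone with the aluminium hydride at low temperature stops at the aluminium hemiacetal and gives the lactol on work-up.

Step 10
Reactants: 19 (3S)-3-methyloxolane-2,3-diol
Product: 20 (3S)-3-methylpent-4-ene-1,3-diol
Conditions: Ph3PCH3Br, KOt-Bu (excess), THF, 0 → 40 °C
Reagents that add atoms: methyltriphenylphosphonium bromide, C[P+](c1ccccc1)(c1ccccc1)c1ccccc1.[Br-]
Why: Wittig methylenation of the open hydroxy aldehyde form of the lactol makes the vinyl group on the carbinol carbon and frees the primary alcohol at the other end.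

Step 11
Reactants: 20 (3S)-3-methylpent-4-ene-1,3-diol
Product: 21 (3S)-5-iodo-3-methylpent-1-en-3-ol
Conditions: I2, PPh3, imidazole, CH2Cl2, 0 °C
Reagents that add atoms: iodine, II
Why: Iodination through the alkoxyphosphonium ion (Appel-type) is selective for the primary hydroxyl, the tertiary one being too hindered to be activated at 0 °C.

Step 12
Reactants: 21 (3S)-5-iodo-3-methylpent-1-en-3-ol
Product: 22 tert-butyl{[(3S)-5-iodo-3-methylpent-1-en-3-yl]oxy}dimethylsilane
Conditions: TBSOTf, 2,6-lutidine, CH2Cl2, −78 → 0 °C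
Reagents that add atoms: tert-butyldimethylsilyl trifluoromethanesulfonate, CC(C)(C)[Si](C)(C)OS(=O)(=O)C(F)(F)F
Why: Silyl triflate silylation protects the tertiary allylic alcohol as an ether that withstands enolate, hydride, ylide and mild acid conditions.

Step 13
Reactants: 14 (3aR,7aR)-3a-methyl-3a,4-dihydro-1-benzofuran-2,5(3H,7aH)-dione; 22 tert-butyl{[(3S)-5-iodo-3-methylpent-1-en-3-yl]oxy}dimethylsilane
Product: 24 (3aS,4S,7aR)-4-[(3S)-3-(tert-butyldimethylsilyloxy)-3-methylpent-4-en-1-yl]-3a-methyl-3a,4-dihydro-1-benzofuran-2,5(3H,7aH)-dione, via lithium dienolate 23 (not isolated)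
Conditions: LiN(i-Pr)2 (1.05 equiv), THF, −78 °C; then 22, HMPA, −78 → −20 °C
Reagents that add atoms: none
Why: Kinetic deprotonation at C2, the only α-CH2, gives the cross-conjugated lithium dienolate, which is alkylated by the primary iodide (enolate SN2 alkylation) on the convex face of the cis-fused bicycle, anti to the lactone arm on C3, so the side chain at C2 ends up cis to the C3 methyl.

Step 14
Reactants: 24 alkylated enone lactone
Product: 25 (3aS,4S,7aR)-4-[(3S)-3-(tert-butyldimethylsilyloxy)-3-methylpent-4-en-1-yl]-3a-methylhexahydro-1-benzofuran-2,5-dione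
Conditions: [(Ph3P)CuH]6, toluene, H2O (2 equiv), rt; aq. NH4Cl
Reagents that add atoms: none
Why: Conjugate reduction by the phosphine-stabilised copper hydride delivers hydride to C5 of the enone only, leaving the vinyl group and the lactone alone, and the copper enolate forms toward C6, so the C2 stereocentre is not enolised.

Step 15
Reactants: 25 keto lactone
Product: 26 (3aS,4S,5R,7aR)-4-[(3S)-3-(tert-butyldimethylsilyloxy)-3-methylpent-4-en-1-yl]-5-hydroxy-3a,5-dimethylhexahydro-1-benzofuran-2(3H)-one
Conditions: MeMgBr, CeCl3 (anhydrous), THF, −78 °C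
Reagents that add atoms: methylmagnesium bromide, C[Mg]Br
Why: Organocerium 1,2-addition is non-basic (no epimerisation at C2) and much faster at the ketone than at the lactone; in the chair that keeps the C2 side chain equatorial the C3 methyl is axial and blocks its own face, so methyl enters equatorially from the opposite face and the C1 hydroxyl ends up axial, cis to the side chain.

Step 16
Reactants: 26 hydroxy lactone
Product: 27 (3aS,4S,5R,7aR)-4-[(3S)-3-(tert-butyldimethylsilyloxy)-3-methylpent-4-en-1-yl]-3a,5-dimethyl-5-(triethylsilyloxy)hexahydro-1-benzofuran-2(3H)-one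
Conditions: TESOTf, 2,6-lutidine, CH2Cl2, 0 °C → rt
Reagents that add atoms: triethylsilyl trifluoromethanesulfonate, CC[Si](CC)(CC)OS(=O)(=O)C(F)(F)F
Why: Silyl triflate silylation caps the hindered tertiary C1 alcohol so that it can neither be activated nor act as a transannular nucleophile when C4 is brominated later.

Step 17
Reactants: 27 bis-silyl lactone
Product: 28 the corresponding γ-lactol (octahydro-1-benzofuran-2-ol)
Conditions: i-Bu2AlH (1.2 equiv), CH2Cl2, −78 °C; aq. potassium sodium tartrate
Reagents that add atoms: none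
Why: Low-temperature aluminium hydride reduction stops at the lactol, which keeps the C4 oxygen tied up while exposing the arm carbon as a latent aldehyde.

Step 18
Reactants: 28 γ-lactol
Product: 30 δ-lactol (octahydro-2H-chromen-2-ol) with one more carbon in the arm, via methyl enol ether 29 (not isolated)
Conditions: Ph3P(CH2OMe)Cl, KN(SiMe3)2, THF, 0 °C → rt; then oxalic acid, THF–H2O, rt
Reagents that add atoms: (methoxymethyl)triphenylphosphonium chloride, COC[P+](c1ccccc1)(c1ccccc1)c1ccccc1.[Cl-]; water, O
Why: Wittig methoxymethylenation of the open aldehyde form followed by mild acid hydrolysis of the enol ether is the standard one-carbon aldehyde homologation, and the new aldehyde is trapped by the C4 hydroxyl as a six-membered lactol.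

Step 19
Reactants: 30 δ-lactol
Product: 31 (1R,2S,3S,4R)-configured homoprenyl alcohol (free axial C4–OH, target locants)
Conditions: i-PrPPh3I, n-BuLi, THF, 0 °C → rt
Reagents that add atoms: isopropyltriphenylphosphonium iodide, CC(C)[P+](c1ccccc1)(c1ccccc1)c1ccccc1.[I-]
Why: Wittig olefination of the lactol's aldehyde form with the isopropylidene ylide completes the homoprenyl chain as a trisubstituted alkene that has no geometric isomers and releases the C4 hydroxyl.

Step 20
Reactants: 31 homoprenyl alcohol
Product: 32 (1R,2S,3S,4S)-configured C4 bromide (bis-silyl ether of the target)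
Conditions: CBr4, PPh3, pyridine, toluene, 60 °C
Reagents that add atoms: carbon tetrabromide, BrC(Br)(Br)Br
Why: In the Appel reaction the axial C4 hydroxyl becomes an alkoxyphosphonium ion that bromide displaces from the opposite face (SN2, inversion), so the bromide ends up equatorial, trans to the homoprenyl chain and cis to the C3 methyl.

Step 21
Reactants: 32 bis-silyl bromide
Product: 33 (1R,2S,3S,4S)-4-bromo-2-[(3S)-3-hydroxy-3-methylpent-4-en-1-yl]-1,3-dimethyl-3-(4-methylpent-3-en-1-yl)cyclohexan-1-ol
Conditions: Bu4NF, THF, rt → 45 °C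
Reagents that add atoms: none
Why: Fluoride-mediated desilylation frees both tertiary alcohols; the equatorial neopentyl bromide has no anti-periplanar hydrogen and is inert to fluoride.

**Compound list**

1 | benzoic acid | OC(=O)c1ccccc1 | starting material
2 | iodomethane | CI | starting material
3 | dilithium (cyclohexa-2,5-dien-1-ylidene)methanediolate | [Li+].[Li+].[O-]C([O-])=C1C=CCC=C1 | intermediate (not isolated)
4 | 1-methylcyclohexa-2,5-diene-1-carboxylic acid | CC1(C(=O)O)C=CCC=C1 | intermediate
5 | 1-methylcyclohexa-2,5-diene-1-carbonyl chloride | CC1(C(=O)Cl)C=CCC=C1 | intermediate (not isolated)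
6 | 2-diazo-1-(1-methylcyclohexa-2,5-dien-1-yl)ethan-1-one | CC1(C(=O)C=[N+]=[N-])C=CCC=C1 | intermediate
7 | 2-(1-methylcyclohexa-2,5-dien-1-yl)ethen-1-one (ketene) | CC1(C=C=O)C=CCC=C1 | intermediate (not isolated)
8 | 2-(1-methylcyclohexa-2,5-dien-1-yl)acetic acid | CC1(CC(=O)O)C=CCC=C1 | intermediate
9 | N-bromosuccinimide | O=C1CCC(=O)N1Br | starting material
10 | (3aS,7S,7aS)-7-bromo-3a-methyl-3a,6,7,7a-tetrahydro-1-benzofuran-2(3H)-one (cis-fused; Br trans to the lactone oxygen) | C1=CC[C@H](Br)[C@H]2OC(=O)C[C@@]12C | intermediate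
11 | B-alkyl-9-borabicyclo[3.3.1]nonane from 10, boron on C1 (benzofuranone C5), C1 configuration undefined | C1C(B3C4CCCC3CCC4)C[C@H](Br)[C@H]2OC(=O)C[C@@]12C | intermediate (not isolated)
12 | (3aR,7S,7aS)-7-bromo-5-hydroxy-3a-methylhexahydro-1-benzofuran-2(3H)-one (C5 epimers) | C1C(O)C[C@H](Br)[C@H]2OC(=O)C[C@@]12C | intermediate
13 | (3aR,7S,7aS)-7-bromo-3a-methylhexahydro-1-benzofuran-2,5-dione | C1C(=O)C[C@H](Br)[C@H]2OC(=O)C[C@@]12C | intermediate (not isolated)
14 | (3aR,7aR)-3a-methyl-3a,4-dihydro-1-benzofuran-2,5(3H,7aH)-dione (cis-fused enone lactone) | C1C(=O)C=C[C@H]2OC(=O)C[C@@]12C | intermediate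
15 | (S)-citramalic acid, (2S)-2-hydroxy-2-methylbutanedioic acid | OC(=O)[C@@](C)(O)CC(=O)O | starting material
16 | 2-[(4S)-2,2,4-trimethyl-5-oxo-1,3-dioxolan-4-yl]acetic acid | O=C1OC(C)(C)O[C@@]1(C)CC(=O)O | intermediate
17 | (5S)-5-(2-hydroxyethyl)-2,2,5-trimethyl-1,3-dioxolan-4-one | O=C1OC(C)(C)O[C@@]1(C)CCO | intermediate (not isolated)
18 | (3S)-3-hydroxy-3-methyloxolan-2-one | O=C1OCC[C@]1(C)O | intermediate
19 | (3S)-3-methyloxolane-2,3-diol (anomers) | OC1OCC[C@]1(C)O | intermediate
20 | (3S)-3-methylpent-4-ene-1,3-diol | C=C[C@@](C)(O)CCO | intermediate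
21 | (3S)-5-iodo-3-methylpent-1-en-3-ol | C=C[C@@](C)(O)CCI | intermediate
22 | tert-butyl{[(3S)-5-iodo-3-methylpent-1-en-3-yl]oxy}dimethylsilane | C=C[C@@](C)(O[Si](C)(C)C(C)(C)C)CCI | intermediate
23 | lithium dienolate of 14 (C1–O–Li, C1=C2 and C5=C6) | C1=C([O-])C=C[C@H]2OC(=O)C[C@@]12C.[Li+] | intermediate (not isolated)
24 | (3aS,4S,7aR)-4-[(3S)-3-(tert-butyldimethylsilyloxy)-3-methylpent-4-en-1-yl]-3a-methyl-3a,4-dihydro-1-benzofuran-2,5(3H,7aH)-dione (side chain cis to the angular methyl) | [C@@H]1(CC[C@](C)(O[Si](C)(C)C(C)(C)C)C=C)C(=O)C=C[C@H]2OC(=O)C[C@@]12C | intermediate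
25 | (3aS,4S,7aR)-4-[(3S)-3-(tert-butyldimethylsilyloxy)-3-methylpent-4-en-1-yl]-3a-methylhexahydro-1-benzofuran-2,5-dione | [C@@H]1(CC[C@](C)(O[Si](C)(C)C(C)(C)C)C=C)C(=O)CC[C@H]2OC(=O)C[C@@]12C | intermediate
26 | (3aS,4S,5R,7aR)-4-[(3S)-3-(tert-butyldimethylsilyloxy)-3-methylpent-4-en-1-yl]-5-hydroxy-3a,5-dimethylhexahydro-1-benzofuran-2(3H)-one | [C@@H]1(CC[C@](C)(O[Si](C)(C)C(C)(C)C)C=C)[C@](C)(O)CC[C@H]2OC(=O)C[C@@]12C | intermediate
27 | (3aS,4S,5R,7aR)-4-[(3S)-3-(tert-butyldimethylsilyloxy)-3-methylpent-4-en-1-yl]-3a,5-dimethyl-5-(triethylsilyloxy)hexahydro-1-benzofuran-2(3H)-one | [C@@H]1(CC[C@](C)(O[Si](C)(C)C(C)(C)C)C=C)[C@](C)(O[Si](CC)(CC)CC)CC[C@H]2OC(=O)C[C@@]12C | intermediate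
28 | γ-lactol of 27: the octahydro-1-benzofuran-2-ol with the same substituents and configuration (anomers) | [C@@H]1(CC[C@](C)(O[Si](C)(C)C(C)(C)C)C=C)[C@](C)(O[Si](CC)(CC)CC)CC[C@H]2OC(O)C[C@@]12C | intermediate
29 | ring-opened hydroxy enol ether: cyclohexane with free C4–OH (cis to the arm) and a 3-methoxyprop-2-en-1-yl arm on C3 (E/Z), other groups as in 27 | [C@@H]1(CC[C@](C)(O[Si](C)(C)C(C)(C)C)C=C)[C@](C)(O[Si](CC)(CC)CC)CC[C@@H](O)[C@@]1(C)CC=COC | intermediate (not isolated)
30 | δ-lactol: cis-fused octahydro-2H-chromen-2-ol formed from the C4 oxygen and the three-carbon arm on C3 (anomers), other groups as in 27 | [C@@H]1(CC[C@](C)(O[Si](C)(C)C(C)(C)C)C=C)[C@](C)(O[Si](CC)(CC)CC)CC[C@H]2OC(O)CC[C@@]12C | intermediate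
31 | (1R,2S,3S,4R; target locants) 2-[(3S)-3-(tert-butyldimethylsilyloxy)-3-methylpent-4-en-1-yl]-1,3-dimethyl-3-(4-methylpent-3-en-1-yl)-1-(triethylsilyloxy)cyclohexan-4-ol | [C@@H]1(CC[C@](C)(O[Si](C)(C)C(C)(C)C)C=C)[C@](C)(O[Si](CC)(CC)CC)CC[C@@H](O)[C@@]1(C)CCC=C(C)C | intermediate
32 | (1R,2S,3S,4S; target locants) 4-bromo-2-[(3S)-3-(tert-butyldimethylsilyloxy)-3-methylpent-4-en-1-yl]-1,3-dimethyl-3-(4-methylpent-3-en-1-yl)-1-(triethylsilyloxy)cyclohexane | [C@@H]1(CC[C@](C)(O[Si](C)(C)C(C)(C)C)C=C)[C@](C)(O[Si](CC)(CC)CC)CC[C@H](Br)[C@@]1(C)CCC=C(C)C | intermediate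
33 | (1R,2S,3S,4S)-4-bromo-2-[(3S)-3-hydroxy-3-methylpent-4-en-1-yl]-1,3-dimethyl-3-(4-methylpent-3-en-1-yl)cyclohexan-1-ol (CNP0237376.1) | C=C[C@@](C)(O)CC[C@H]1[C@](C)(CCC=C(C)C)[C@@H](Br)CC[C@@]1(C)O | target

**Step count and risks**

Total: 21 steps. Longest linear sequence: 15 steps (steps 1–6 and 13–21); steps 7–12 make the side-chain iodide.

The three steps most likely to fail:

1. Step 13. C-alkylation at an enolate carbon next to a quaternary centre by an unactivated primary iodide may be slow. Proton transfer to the extended dienolate could then divert alkylation to C6 or to oxygen, and the facial preference may be modest. The fallback sets out from 14 and comes back at 24. Enone 14 would be condensed with 1,1-dimethylhydrazine (AcOH cat., EtOH) to the N,N-dimethylhydrazone F1. Its azaenolate (LiN(i-Pr)2, THF, −78 °C), a far better nucleophile toward alkyl iodides, would be alkylated with 22 at C2 to give the alkylated hydrazone F2. Buffered CuCl2 in aqueous THF would then release ketone 24.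

2. Step 20. The alkoxyphosphonium ion at the axial neopentylic C4 may not undergo substitution. It may instead lose a proton from C5, trigger a 1,2-shift of the anti-periplanar C3 methyl, or be intercepted across the ring by the C1 oxygen. The fallback sets out from 31 and comes back at 32, and separates activation from displacement. Alcohol 31 would be converted with chloromethanesulfonyl chloride and pyridine at 0 °C into the chloromethanesulfonate F3, a small, isolable and very reactive sulfonate. LiBr in N,N-dimethylformamide at 40–60 °C would then displace it with inversion to give 32.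

3. Step 15. Facial selectivity may be poor because the cis-fused keto lactone can also react through a second chair with the side chain axial, and the lactone can compete for the nucleophile. The fallback sets out from 25 and comes back at 33; it postpones the methyl addition to a monocyclic ketone whose chair is fixed by an equatorial bromide.
   - Ketone 25 would be masked as the 1,3-dioxolane F4 (ethylene glycol, pyridinium tosylate, benzene, reflux).
   - The lactone would be reduced to the lactol F5 (i-Bu2AlH, −78 °C).
   - Homologation through the enol ether F6 would give the δ-lactol F7 (Ph3P=CHOMe; oxalic acid, THF–H2O, 0 °C).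
   - Olefination with Ph3P=CMe2 would give the ketal alcohol F8.
   - Pyridinium tosylate in wet acetone would free the hydroxy ketone F9.
   - Bromination with inversion as in step 20 would give the bromo ketone F10.
   - MeMgBr–CeCl3 would attack equatorially, anti to the axial C3 methyl, to give the mono-silylated bromo diol F11.
   - Bu4NF would return to 33.

Further compounds
F1 | step 13 | N,N-dimethylhydrazone of enone lactone 14 | C1C(=NN(C)C)C=C[C@H]2OC(=O)C[C@@]12C
F2 | step 13 | N,N-dimethylhydrazone of alkylated enone lactone 24 | [C@@H]1(CC[C@](C)(O[Si](C)(C)C(C)(C)C)C=C)C(=NN(C)C)C=C[C@H]2OC(=O)C[C@@]12C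
F3 | step 20 | chloromethanesulfonate of alcohol 31 | [C@@H]1(CC[C@](C)(O[Si](C)(C)C(C)(C)C)C=C)[C@](C)(O[Si](CC)(CC)CC)CC[C@@H](OS(=O)(=O)CCl)[C@@]1(C)CCC=C(C)C
F4 | step 15 | 1,3-dioxolane (C1 ketal) of keto lactone 25 | [C@@H]1(CC[C@](C)(O[Si](C)(C)C(C)(C)C)C=C)C3(OCCO3)CC[C@H]2OC(=O)C[C@@]12C
F5 | step 15 | γ-lactol of F4 | [C@@H]1(CC[C@](C)(O[Si](C)(C)C(C)(C)C)C=C)C3(OCCO3)CC[C@H]2OC(O)C[C@@]12C
F6 | step 15 | ring-opened hydroxy methyl enol ether from F5 | [C@@H]1(CC[C@](C)(O[Si](C)(C)C(C)(C)C)C=C)C3(OCCO3)CC[C@@H](O)[C@@]1(C)CC=COC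
F7 | step 15 | homologated δ-lactol with C1 dioxolane | [C@@H]1(CC[C@](C)(O[Si](C)(C)C(C)(C)C)C=C)C3(OCCO3)CC[C@H]2OC(O)CC[C@@]12C
F8 | step 15 | homoprenyl C4 alcohol with C1 dioxolane | [C@@H]1(CC[C@](C)(O[Si](C)(C)C(C)(C)C)C=C)C3(OCCO3)CC[C@@H](O)[C@@]1(C)CCC=C(C)C
F9 | step 15 | C4-hydroxy C1 ketone with homoprenyl and silylated side chain | [C@@H]1(CC[C@](C)(O[Si](C)(C)C(C)(C)C)C=C)C(=O)CC[C@@H](O)[C@@]1(C)CCC=C(C)C
F10 | step 15 | C4-bromo C1 ketone (bromide equatorial, inverted) | [C@@H]1(CC[C@](C)(O[Si](C)(C)C(C)(C)C)C=C)C(=O)CC[C@H](Br)[C@@]1(C)CCC=C(C)C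
F11 | step 15 | target with the side-chain tertiary alcohol still as its tert-butyldimethylsilyl ether | [C@@H]1(CC[C@](C)(O[Si](C)(C)C(C)(C)C)C=C)[C@](C)(O)CC[C@H](Br)[C@@]1(C)CCC=C(C)C
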